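In a one-step world a molecule of starting material meets one fork each minute: it stays, or it crosses to product. If its chance of crossing is the same whatever the charge, the fraction of the charge left follows from that chance and the clock. Here is what we have and what is asked.

| flask | starting material | remark | time |
|---|---|---|---|
| amber | 0.75 M | run made earlier |  |
| violet | 3 M | run made earlier |  |
| south | 1.5 M |  | 2.5 min |
| north | 1.5 M |  | 3.0 min |

| run | time / min | product / % | starting material / % |
|---|---|---|---|
| amber | 0.333 | 5 | 97 |
| amber | 0.833 | 11 | 90 |
| amber | 1.50 | 20 | 78 |
| amber | 2.50 | 32 | 68 |
| violet | 0.333 | 2 | 95 |
| violet | 0.833 | 14 | 90 |
| violet | 1.50 | 18 | 81 |
| violet | 2.50 | 31 | 69 |

(readings scatter by 1.5 percentage points)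

- the analysis behind the earlier runs scatters by 1.5 percentage points, standard deviation

1. which of these there is most of at the end, counted by the starting material in it, south (product / starting material)
2. which of these there is most of at the end, counted by the starting material in it, north (product / starting material)
3. how much there is at the end of the one of these that leads, in percent of the starting material charged: south
4. how much there is at the end of the one of these that leads, in percent of the starting material charged: north

Which numbers must we know well? The charge matters little: going from 0.75 M to 3 M leaves 68% against 69% at 2.50 min, a gap smaller than the scatter of 1.5 percentage points. So we drop the charge from the reckoning. Time matters: the amber run fell from 78% to 68% between 1.50 min and 2.50 min, so north's extra time should cost about 5 points. The chance itself must be known well: we read it at 2.50 min, the time asked for south, so the scatter of those readings goes straight into our answer for south.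

Now the number. We call it the minute chance, the share of the starting material present that crosses to product per minute (the first-order rate constant). Read from those two last readings, it is 0.151 min⁻¹. The fraction left is the exponential of minus chance times time, so our reckoning gives 68.5% for south and 63.5% for north.

The forecast names starting material in south at 68.5% (66.5% to 70.5%) and starting material in north at 64% (61% to 66.5%), holding that “the fractional rate doesn't depend on concentration”. Our north figure stands slightly lower.

South ends with 68.9% starting material and 31.1% product, north with 64.0% and 36.0%, both inside the forecast's ranges.

    starting material ⇌ product (K = 40.0, k = 0.00250 s⁻¹)

The same flask as south, read at 6.0 min, has product in the lead: the minute chance gives 40.4% starting material there, and that flask holds 41.2% starting material against 58.8% product.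

The earlier runs and the new flask were generated by integration with constants of no real substance.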